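## Structural features

The target is a linear, twofold-symmetric chain of six six-membered carbocycles, A–B–C–C'–B'–A', joined by five CH2 bridges. Rings B, C, C' and B' are fully substituted butanoylphloroglucinols; in the numbering used throughout, C1 carries the butanoyl group, O2, O4 and O6 are hydroxyls, and C3 and C5 each carry a bridge. Rings A and A' are enolised 2-butanoyl-4,4-dimethylcyclohexane-1,3,5-triones joined through C6. Their CMe2 carbon is not stereogenic, so the molecule has no stereocentre and nothing stereochemical has to be set or kept. The fragile elements are the bridges themselves: each is a bis(hydroxyaryl)methane that can open to a quinone methide in base (exchange of bridges between rings) or break after ipso-protonation in strong acid; the polyphenol and triketone enol units are also air-sensitive. The real difficulty is pairing and order, because five nearly identical ring–CH2–ring bonds must be formed between rings of similar nucleophilicity without statistical mixtures. The key step exploits the C–C' dimer, in which each ring has a single unsubstituted carbon, C3. C3 lies ortho to O2 and to O4 (the non-chelated hydroxyl para to the ketone) and para to O6, while C5 holds the central bridge and C1 the ketone, so a benzyl group parked on oxygen can settle on carbon only at C3.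

## Logic of the disconnections

15 to 12 plus two 13. The two outer bonds between C6 of rings A and A' and the bridge carbons are cut, and each bridge carbon stays on ring B or B' as a formyl group. The end rings are the most base- and air-sensitive parts, so they are attached last. With the one-carbon unit at the aldehyde level on 12 and the nucleophile on 13, neither partner can couple with itself. The hexamer becomes a tetramer and two identical small units. The forward step must condense a hydrogen-bonded aldehyde with C6 of 13 and reduce the alkylidene 14 at once, under conditions too mild for bridge exchange.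

12 to 11. The two formyl C–C bonds on rings B and B' are cut. 11 has exactly two aromatic C–H bonds, one on each outer ring, so electrophilic formylation needs no regiocontrol. The forward step must stop cleanly on a dodecaphenol and must not attack bridge-bearing carbons.

11 to 10. Six O–CH3 bonds on rings B and B' are cut. As methyl ethers these rings are non-acidic, cannot form quinone methides, and stabilise the benzylic cation of the key step. The forward step is a global ether cleavage that must leave the diarylmethane links intact.

10 to 9 (key disconnection). The two bonds between the benzylic CH2 of rings B and B' and C3 of rings C and C' are cut, and the benzyl groups are placed on O4 and O4'. This turns a bimolecular C–C union of two similar rings into an isomerisation. The pairing of rings is settled beforehand in a neutral, stoichiometric step, and the cation is generated only beside its acceptor. Three design decisions follow.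
- The four ortho hydroxyls of rings C and C' stay free: any benzyl group they capture is again an acid-labile ether whose only outlet is C3.
- Ring B is left unblocked: a halogen at its free carbon would twist the para methoxy group out of conjugation, weaken ionisation, and cost extra steps.
- The forward step must make heterolysis easier than any reaction of the central bridge and must return the cation to ring C before it reaches the free carbon of ring B in another molecule.

9 to 4 plus two 8. The two O–CH2 bonds are cut. O4 is the most acidic and least hindered hydroxyl of each ring, and a redox-dehydration with alcohol 8 avoids a benzylic halide, which would alkylate its own activated free ring carbon. A hexaphenol is not intrinsically limited to two benzyl groups, so the count is set by stoichiometry and by the acidity gap. The position on oxygen is less critical than the count, because every O-benzyl isomer has C3 as its only destination.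

8 to 7 to 6 to 5 plus 2. In turn the benzylic C–O bond (reduction), the formyl C–C bond and the acyl C–C bond are cut, reaching a symmetrical triether. Each forward step must stop at mono-substitution, and the reduction must select the aldehyde over the ketone flanked by two methoxy groups.

4 to two 3 plus a one-carbon electrophile; 3 to 1 plus 2. The two bonds of the central bridge are cut, then the acyl C–C bond. The free carbons of 3 are equivalent, so only one dimer constitution can form. The forward coupling must stop at the dimer.

13 to 3. The two C–CH3 bonds at one ring carbon are cut, so 3 serves rings A, A', C and C'. The forward step needs geminal C-methylation, not O-methylation, and no more than two methyl groups.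

## Other disconnections considered

Alternative 1: The cut is the bond between the central bridge carbon and ring C', giving two trimers. Forward, the formyl trimer A2, the parent trimer A3 and phenylboronic acid A4 would condense to the benzodioxaborin A1. Boron ties O4' of A3 to the aldehyde of A2, the free carbon of ring C' attacks the activated carbonyl, and the benzylic C–O bond of A1 must then be reduced to CH2.
- In favour: it is the most convergent plan (3 + 3). The electrophile is delivered from the neighbouring oxygen and never exists as a free cation, so on shielding from crossover onto ring B it is the better plan.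
- Against: A2 and A3 carry many competing boron-binding sites (a hydroxy-ketone chelate on every ring and the triketone enols of ring A), so the templating is not secured. The aldehyde of A2 is a vinylogous acid and a poor electrophile. Removing the benzylic oxygen needs hydride and acid in the presence of four other acid-labile bridges.
- Comparison: both plans leave no regiochemical ambiguity at the new bond (equal). The alternative does not use the twofold symmetry, since A2 and A3 each need two controlled cross-couplings and differ in their end groups, plus an extra reduction. It should therefore be longer than the two-directional chosen plan.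

Alternative 2: The cut removes two ring bonds from each of rings B and B', which are built de novo. Forward, the bis(siloxyalkyne) A6 would be heated with two equivalents of 3-ethoxycyclobutenone A7 in a Danheiser benzannulation (cycloaddition of the vinylketene, ring opening, six-electron electrocyclisation) to give A5.
- In favour: the pericyclic cascade fixes the new ring's substitution pattern, placing the carbon that bears the CH2 link between the new hydroxyl and the silyloxy carbon. This regiocontrol equals that of the chosen plan. The thermal, neutral conditions and the absence of any benzylic cation are better than a Lewis-acid step. Its two-directional use of symmetry is equal.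
- Against: A5 has no butanoyl group on any ring. Four late acylations would be needed, those on rings B and B' at one of two free carbons. The ring B oxygens emerge in three different forms although the target needs three identical hydroxyls. A6 itself needs a multistep homologation of a protected dimer.
- Comparison: the chosen plan uses every ring as a preformed butanoylphloroglucinol and should be considerably shorter.

Alternative 3: The cut is one ring bond in each of rings C and C', between the acyl-bearing carbon and the carbon that was the lactone carbonyl. Forward, the bis-pyranone A8 would be opened by Mg(OMe)2 A9 to a bis(triketo ester), and each chain would close by Claisen condensation to A10, which is the same compound as 4.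
- In favour: the bridge is installed on pyranones whose C3 is the only strongly nucleophilic carbon, so higher oligomers are excluded. On that point it is better than step 2. It also places the butanoyl group without a Friedel–Crafts acylation.
- Against: A8 needs a 6-(2-oxopentyl)pyranone that takes several steps to make, against two steps from 1 to 4. Aldol closure to a resorcinol isomer and retro-Claisen cleavage compete. The alternative stops at 4 and does not address the attachment of rings B and A.
- Comparison: everything after 4 would be the same (equal). It should be about three steps longer.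

Key step: step 7

Assumption: 9 and 10 are isomers (C49H60O16) and their ring patterns map onto the target (C69H80O24), so step 7 is a true isomerisation; the enol forms drawn are single representations of equilibrating tautomers.

## Route

Step 1
Reactants: 1 phloroglucinol; 2 butanoyl chloride
Product: 3 1-(2,4,6-trihydroxyphenyl)butan-1-one
Conditions: AlCl3 (3.5 equiv), PhNO2/CH2Cl2, 0 °C → 45 °C; aq. HCl
Reagents that add atoms: none
Why: Friedel–Crafts C-acylation of the symmetrical triphenol; the first acyl group deactivates the ring, so monoacylation should dominate.

Step 2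
Reactants: 3 1-(2,4,6-trihydroxyphenyl)butan-1-one (3 equiv relative to formaldehyde)
Product: 4 bis(3-butanoyl-2,4,6-trihydroxyphenyl)methane (C–C' dimer)
Conditions: 37% aq. HCHO (1 equiv), 0.25 M aq. NaOH, 0 °C, 15 min, N2; then 1 M HCl
Reagents that add atoms: formaldehyde, C=O
Why: Base-mediated phenol–formaldehyde condensation (hydroxymethylation, then a second C-alkylation); the two free carbons of 3 are equivalent, so one constitution results, and excess 3 limits higher oligomers.

Step 3
Reactants: 5 1,3,5-trimethoxybenzene; 2 butanoyl chloride
Product: 6 1-(2,4,6-trimethoxyphenyl)butan-1-one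
Conditions: AlCl3 (1.1 equiv), CH2Cl2, −10 → 0 °C, 1 h
Reagents that add atoms: none
Why: Friedel–Crafts acylation of a strongly activated arene; low temperature and short time avoid chelation-assisted loss of an ortho methyl ether.

Step 4
Reactants: 6 1-(2,4,6-trimethoxyphenyl)butan-1-one
Product: 7 3-butanoyl-2,4,6-trimethoxybenzaldehyde
Conditions: POCl3 (1.5 equiv), DMF, 0 °C → 40 °C; then ice/H2O
Reagents that add atoms: N,N-dimethylformamide, CN(C)C=O; water, O
Why: Vilsmeier–Haack formylation; the ketone is twisted out of conjugation by two ortho methoxy groups, so the ring stays activated, its two free carbons are equivalent, and the first formyl group deactivates the ring against a second.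

Step 5
Reactants: 7 3-butanoyl-2,4,6-trimethoxybenzaldehyde
Product: 8 1-[3-(hydroxymethyl)-2,4,6-trimethoxyphenyl]butan-1-one
Conditions: NaBH4 (0.6 equiv), MeOH/THF, −20 → 0 °C; neutral work-up
Reagents that add atoms: none
Why: Chemoselective borohydride reduction; the aldehyde is far more electrophilic than the aryl ketone flanked by two methoxy groups, and a neutral work-up protects the acid-sensitive benzylic alcohol.

Step 6
Reactants: 4 bis(3-butanoyl-2,4,6-trihydroxyphenyl)methane; 8 1-[3-(hydroxymethyl)-2,4,6-trimethoxyphenyl]butan-1-one (2.1 equiv)
Product: 9 bis{3-butanoyl-2,4-dihydroxy-6-[(3-butanoyl-2,4,6-trimethoxyphenyl)methoxy]phenyl}methane (each benzyl group on O4, the oxygen para to the ketone)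
Conditions: PPh3 (2.3 equiv), DIAD (2.3 equiv, slow addition), THF, 0 °C → rt
Reagents that add atoms: none
Why: Mitsunobu etherification; the betaine deprotonates the most acidic, non-chelated hydroxyl of each ring (O4) and the aryloxide displaces Ph3PO from the activated benzylic alcohol. Limiting 8 to two equivalents caps the benzyl count, and no benzylic halide, which would alkylate its own free ring carbon, is handled.

Step 7
Reactants: 9 bis{3-butanoyl-2,4-dihydroxy-6-[(3-butanoyl-2,4,6-trimethoxyphenyl)methoxy]phenyl}methane
Product: 10 bis{3-butanoyl-5-[(3-butanoyl-2,4,6-trimethoxyphenyl)methyl]-2,4,6-trihydroxyphenyl}methane (tetramer B–C–C'–B', rings B and B' as trimethyl ethers)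
Conditions: Sc(OTf)3 (20 mol %), CH2Cl2 (0.003 M), 4 Å MS, −20 °C → rt
Reagents that add atoms: none
Why: Sc(OTf)3 coordinates the ether oxygen O4 and the O–CH2 bond ionises to a contact ion pair of the 3-butanoyl-2,4,6-trimethoxybenzyl cation (two ortho and one para methoxy donor) and the scandium-bound aryloxide of ring C. Return to oxygen is degenerate, whereas collapse at the neighbouring carbon C3 gives a cyclohexadienone that tautomerises to the phenol, so the C-benzyl isomer should accumulate; the same sequence on ring C' forms the second bond. The closest known reaction type is the acid-catalysed 1,3-shift of benzyl aryl ethers to ortho-benzylphenols, here twofold and with an unusually stabilised migrating group. No ring is closed and no stereocentre is created; the step forms the two CH2–C3 bonds. Within ring C the selectivity needed is C3 over C5 and C1, and the substrate secures it because C5 carries the central bridge and C1 the ketone, so attack there cannot be followed by proton loss and reverts. For the same reason a benzyl group lying on O2 or O6, or already on C3 after step 6, ends or stays at C3, so positional isomers of 9 converge on 10. Exchange of benzyl groups between ring C carbons of different molecules is harmless because both groups are identical; the one damaging escape, alkylation of the free carbon of ring B in a second molecule, is bimolecular and is held back by ion pairing in a non-polar solvent, low temperature and high dilution. The four ortho hydroxyls stay unprotected, since a benzyl group caught by one of them is again an acid-labile ether with C3 as its only outlet.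

Step 8
Reactants: 10 bis{3-butanoyl-5-[(3-butanoyl-2,4,6-trimethoxyphenyl)methyl]-2,4,6-trihydroxyphenyl}methane
Product: 11 bis{3-butanoyl-5-[(3-butanoyl-2,4,6-trihydroxyphenyl)methyl]-2,4,6-trihydroxyphenyl}methane (tetramer dodecaol)
Conditions: BBr3 (15 equiv), CH2Cl2, −78 °C → rt; then ice/H2O at 0 °C
Reagents that add atoms: none
Why: Lewis-acid cleavage of aryl methyl ethers; chelation to the ring B ketone assists the two ortho ethers and excess reagent cleaves the para one, while boron-bound aryloxides deactivate the rings toward ipso-protonation at the bridges.

Step 9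
Reactants: 11 bis{3-butanoyl-5-[(3-butanoyl-2,4,6-trihydroxyphenyl)methyl]-2,4,6-trihydroxyphenyl}methane
Product: 12 bis{3-butanoyl-5-[(3-butanoyl-5-formyl-2,4,6-trihydroxyphenyl)methyl]-2,4,6-trihydroxyphenyl}methane (tetramer dialdehyde)
Conditions: POCl3 (5 equiv), DMF (6 equiv), EtOAc, 0 °C → rt; then H2O, rt
Reagents that add atoms: N,N-dimethylformamide, CN(C)C=O; water, O
Why: Vilsmeier–Haack formylation of an acylphloroglucinol; the only aromatic C–H bonds of 11 are C3 of rings B and B', so the site is unambiguous, and aqueous work-up releases the aldehydes and any O-formyl groups.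

Step 10
Reactants: 3 1-(2,4,6-trihydroxyphenyl)butan-1-one
Product: 13 2-butanoyl-3,5-dihydroxy-4,4-dimethylcyclohexa-2,5-dien-1-one (butanoylfilicinic acid)
Conditions: MeI (2.5 equiv), NaOMe (3.5 equiv), MeOH, 0 °C → rt
Reagents that add atoms: iodomethane, CI
Why: Geminal C-methylation of the phloroglucinol polyanion, which dearomatises one ring carbon to the enolised triketone; limiting MeI restrains tri- and tetramethylation, and the two methyl groups are identical, so no stereocentre arises.

Step 11
Reactants: 12 bis{3-butanoyl-5-[(3-butanoyl-5-formyl-2,4,6-trihydroxyphenyl)methyl]-2,4,6-trihydroxyphenyl}methane; 13 2-butanoyl-3,5-dihydroxy-4,4-dimethylcyclohexa-2,5-dien-1-one (2.2 equiv)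
Product: 15 target hexamer A–B–C–C'–B'–A' (CNP0237140.0), via twofold Knoevenagel alkylidene 14 (not isolated)
Conditions: L-proline (0.4 equiv), Hantzsch ester (2.5 equiv), CH2Cl2/EtOH, rt, argon
Reagents that add atoms: none
Why: Organocatalytic reductive Knoevenagel alkylation; each formyl group condenses with C6 of 13, its only unsubstituted and doubly activated ring carbon, and the electron-poor alkylidene is reduced in situ by hydride transfer from the dihydropyridine. Near-neutral conditions at room temperature are chosen to avoid bridge exchange, and no stereocentre is formed.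

## Compound list

1 | phloroglucinol (benzene-1,3,5-triol) | Oc1cc(O)cc(O)c1 | starting material
2 | butanoyl chloride | CCCC(Cl)=O | starting material
3 | 1-(2,4,6-trihydroxyphenyl)butan-1-one | CCCC(=O)c1c(O)cc(O)cc1O | intermediate
4 | bis(3-butanoyl-2,4,6-trihydroxyphenyl)methane (C–C' dimer) | CCCC(=O)c1c(O)cc(O)c(Cc2c(O)cc(O)c(C(=O)CCC)c2O)c1O | intermediate
5 | 1,3,5-trimethoxybenzene | COc1cc(OC)cc(OC)c1 | starting material
6 | 1-(2,4,6-trimethoxyphenyl)butan-1-one | CCCC(=O)c1c(OC)cc(OC)cc1OC | intermediate
7 | 3-butanoyl-2,4,6-trimethoxybenzaldehyde | CCCC(=O)c1c(OC)cc(OC)c(C=O)c1OC | intermediate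
8 | 1-[3-(hydroxymethyl)-2,4,6-trimethoxyphenyl]butan-1-one | CCCC(=O)c1c(OC)cc(OC)c(CO)c1OC | intermediate
9 | bis{3-butanoyl-2,4-dihydroxy-6-[(3-butanoyl-2,4,6-trimethoxyphenyl)methoxy]phenyl}methane (key-step precursor) | CCCC(=O)c1c(O)cc(OCc2c(OC)cc(OC)c(C(=O)CCC)c2OC)c(c1O)Cc1c(O)c(C(=O)CCC)c(O)cc1OCc1c(OC)cc(OC)c(C(=O)CCC)c1OC | intermediate
10 | bis{3-butanoyl-5-[(3-butanoyl-2,4,6-trimethoxyphenyl)methyl]-2,4,6-trihydroxyphenyl}methane (key-step product) | CCCC(=O)c1c(OC)cc(OC)c(c1OC)Cc1c(O)c(C(=O)CCC)c(O)c(c1O)Cc1c(O)c(C(=O)CCC)c(O)c(c1O)Cc1c(OC)cc(OC)c(C(=O)CCC)c1OC | intermediate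
11 | bis{3-butanoyl-5-[(3-butanoyl-2,4,6-trihydroxyphenyl)methyl]-2,4,6-trihydroxyphenyl}methane | CCCC(=O)c1c(O)cc(O)c(c1O)Cc1c(O)c(C(=O)CCC)c(O)c(c1O)Cc1c(O)c(C(=O)CCC)c(O)c(c1O)Cc1c(O)cc(O)c(C(=O)CCC)c1O | intermediate
12 | bis{3-butanoyl-5-[(3-butanoyl-5-formyl-2,4,6-trihydroxyphenyl)methyl]-2,4,6-trihydroxyphenyl}methane | CCCC(=O)c1c(O)c(C=O)c(O)c(c1O)Cc1c(O)c(C(=O)CCC)c(O)c(c1O)Cc1c(O)c(C(=O)CCC)c(O)c(c1O)Cc1c(O)c(C=O)c(O)c(C(=O)CCC)c1O | intermediate
13 | 2-butanoyl-3,5-dihydroxy-4,4-dimethylcyclohexa-2,5-dien-1-one | CCCC(=O)C1=C(O)C(C)(C)C(O)=CC1=O | intermediate
14 | twofold Knoevenagel alkylidene: 12 in which each formyl carbon is a CH= doubly bonded to C6 of a 2-butanoyl-3-hydroxy-4,4-dimethylcyclohex-2-ene-1,5-dione ring | CCCC(=O)C1=C(O)C(C)(C)C(=O)C(=Cc2c(O)c(Cc3c(O)c(Cc4c(O)c(Cc5c(O)c(C=C6C(=O)C(C)(C)C(O)=C(C(=O)CCC)C6=O)c(O)c(C(=O)CCC)c5O)c(O)c(C(=O)CCC)c4O)c(O)c(C(=O)CCC)c3O)c(O)c(C(=O)CCC)c2O)C1=O | intermediate (not isolated)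
15 | target hexamer: 11 carrying on C3 of each outer ring a (5-butanoyl-2,4-dihydroxy-3,3-dimethyl-6-oxocyclohexa-1,4-dien-1-yl)methyl group | CCCC(=O)C1=C(O)C(C)(C)C(O)=C(Cc2c(O)c(Cc3c(O)c(Cc4c(O)c(Cc5c(O)c(CC6=C(O)C(C)(C)C(O)=C(C(=O)CCC)C6=O)c(O)c(C(=O)CCC)c5O)c(O)c(C(=O)CCC)c4O)c(O)c(C(=O)CCC)c3O)c(O)c(C(=O)CCC)c2O)C1=O | target

## Step count and least certain steps

Total step count: 11. Longest linear sequence: 8 steps (5 → 6 → 7 → 8 → 9 → 10 → 11 → 12 → 15; steps 3, 4, 5, 6, 7, 8, 9 and 11).

Step 7 (key step). The most likely failure is escape of the benzyl cation from the ion pair followed by Friedel–Crafts alkylation of the free carbon of ring B in a second molecule, which leads to oligomers. The cause is that the twisted ketone of ring B leaves that carbon about as nucleophilic as C3 of ring C. A second failure is acid-induced ipso-cleavage of the central bridge if triflic acid is released by the chelating hydroxy ketones. The fallback sets out from 4 and rejoins at 11, bypassing 9 and 10. 4 is aminomethylated at its two free carbons with dimethyl(methylidene)ammonium iodide to give bis{3-butanoyl-5-[(dimethylamino)methyl]-2,4,6-trihydroxyphenyl}methane F1. Heating F1 in dioxane with a large excess of 3 expels dimethylamine, and each quinone methide is captured by a free carbon of 3 to give 11.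

Step 6. The most likely failure is uptake of one or three benzyl groups per molecule of 4, or etherification of a chelated hydroxyl, because after O4 is alkylated the remaining hydroxyls are only slightly less acidic. Positional isomers matter less than the count, as explained under step 7. The fallback sets out from 3 and rejoins at 9. 3 is etherified at O4 with one equivalent of 8 under the same redox-dehydration, and 1-{4-[(3-butanoyl-2,4,6-trimethoxyphenyl)methoxy]-2,6-dihydroxyphenyl}butan-1-one F2 is purified at the monomer stage, where only two kinds of hydroxyl exist. Two molecules of F2 are then joined through their equivalent free carbons by formaldehyde in cold dilute NaOH, to which the benzyl ether is stable, giving 9.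

Step 8. The most likely failures are incomplete cleavage of the methyl ethers para to the ketones, and fragmentation of the B–CH2–C links through ipso-protonation by HBr formed from the six free hydroxyls and during the quench. The fallback sets out from 3 and rejoins at 11, replacing methyl by benzyl ethers that are removed without acid.
- Exhaustive O-benzylation of 3 (BnBr, K2CO3, DMF, 70 °C) gives 1-[2,4,6-tris(benzyloxy)phenyl]butan-1-one F3.
- Vilsmeier–Haack formylation gives 2,4,6-tris(benzyloxy)-3-butanoylbenzaldehyde F4.
- NaBH4 gives 1-[2,4,6-tris(benzyloxy)-3-(hydroxymethyl)phenyl]butan-1-one F5.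
- Mitsunobu coupling of two F5 with 4 gives the bis-ether with six benzyloxy groups F6.
- Sc(OTf)3 at low temperature, where simple benzyl ethers do not ionise, gives the hexabenzyl tetramer F7.
- Hydrogenolysis (H2, Pd/C, EtOAc/MeOH) gives 11.

Step 9. The most likely failures are ipso attack of the chloroiminium ion at a bridge-bearing carbon with loss of a hydroxybenzyl fragment, and incomplete twofold formylation of a poorly soluble dodecaphenol. The fallback sets out from 11 and rejoins at 15, bypassing 12 and 14. 11 is aminomethylated at its two free carbons with dimethyl(methylidene)ammonium iodide to give the bis[(dimethylamino)methyl] tetramer F8. Warming F8 with excess 13 expels dimethylamine, and the quinone methides of rings B and B' are captured by C6 of 13.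

Step 11. The most likely failures are slow condensation of the strongly hydrogen-bonded trihydroxybenzaldehyde, addition of a second molecule of 13 to the alkylidene before hydride transfer, and amine-induced bridge exchange. The fallback sets out from 11 and rejoins at 15. It is the classical three-component condensation of 11 with formaldehyde and a large excess of 13 in cold dilute alkali for a few minutes, followed by acidification and separation from the self-coupled end-unit dimer. It makes no new compound, F0.

## Further compounds

F1 | step 7 | bis{3-butanoyl-5-[(dimethylamino)methyl]-2,4,6-trihydroxyphenyl}methane | CCCC(=O)c1c(O)c(CN(C)C)c(O)c(Cc2c(O)c(CN(C)C)c(O)c(C(=O)CCC)c2O)c1O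
F2 | step 6 | 1-{4-[(3-butanoyl-2,4,6-trimethoxyphenyl)methoxy]-2,6-dihydroxyphenyl}butan-1-one | CCCC(=O)c1c(O)cc(OCc2c(OC)cc(OC)c(C(=O)CCC)c2OC)cc1O
F3 | step 8 | 1-[2,4,6-tris(benzyloxy)phenyl]butan-1-one | CCCC(=O)c1c(OCc2ccccc2)cc(OCc2ccccc2)cc1OCc1ccccc1
F4 | step 8 | 2,4,6-tris(benzyloxy)-3-butanoylbenzaldehyde | CCCC(=O)c1c(OCc2ccccc2)cc(OCc2ccccc2)c(C=O)c1OCc1ccccc1
F5 | step 8 | 1-[2,4,6-tris(benzyloxy)-3-(hydroxymethyl)phenyl]butan-1-one | CCCC(=O)c1c(OCc2ccccc2)cc(OCc2ccccc2)c(CO)c1OCc1ccccc1
F6 | step 8 | bis{3-butanoyl-2,4-dihydroxy-6-[(2,4,6-tris(benzyloxy)-3-butanoylphenyl)methoxy]phenyl}methane | CCCC(=O)c1c(O)cc(OCc2c(OCc3ccccc3)cc(OCc3ccccc3)c(C(=O)CCC)c2OCc2ccccc2)c(c1O)Cc1c(O)c(C(=O)CCC)c(O)cc1OCc1c(OCc2ccccc2)cc(OCc2ccccc2)c(C(=O)CCC)c1OCc1ccccc1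
F7 | step 8 | bis{3-butanoyl-5-[(2,4,6-tris(benzyloxy)-3-butanoylphenyl)methyl]-2,4,6-trihydroxyphenyl}methane | CCCC(=O)c1c(OCc2ccccc2)cc(OCc2ccccc2)c(c1OCc1ccccc1)Cc1c(O)c(C(=O)CCC)c(O)c(c1O)Cc1c(O)c(C(=O)CCC)c(O)c(c1O)Cc1c(OCc2ccccc2)cc(OCc2ccccc2)c(C(=O)CCC)c1OCc1ccccc1
F8 | step 9 | bis{3-butanoyl-5-[(3-butanoyl-5-[(dimethylamino)methyl]-2,4,6-trihydroxyphenyl)methyl]-2,4,6-trihydroxyphenyl}methane | CCCC(=O)c1c(O)c(CN(C)C)c(O)c(c1O)Cc1c(O)c(C(=O)CCC)c(O)c(c1O)Cc1c(O)c(C(=O)CCC)c(O)c(c1O)Cc1c(O)c(CN(C)C)c(O)c(C(=O)CCC)c1O
F0 | step 11 | none | none
A1 | alternative 1 | hexamer whose central carbon lies in a 2-phenyl-4H-1,3,2-benzodioxaborin fused to ring C' | CCCC(=O)C1=C(O)C(C)(C)C(O)=C(C1=O)Cc1c(O)c(C(=O)CCC)c(O)c(c1O)Cc1c(O)c(C2OB(c3ccccc3)Oc3c2c(O)c(C(=O)CCC)c(O)c3Cc2c(O)c(C(=O)CCC)c(O)c(c2O)CC2=C(O)C(C)(C)C(O)=C(C(=O)CCC)C2=O)c(O)c(C(=O)CCC)c1O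
A2 | alternative 1 | formyl trimer A–B–C (formyl group on the free carbon of ring C) | CCCC(=O)C1=C(O)C(C)(C)C(O)=C(C1=O)Cc1c(O)c(C(=O)CCC)c(O)c(c1O)Cc1c(O)c(C=O)c(O)c(C(=O)CCC)c1O
A3 | alternative 1 | parent trimer C'–B'–A' (free carbon on ring C') | Oc1cc(O)c(C(=O)CCC)c(O)c1Cc1c(O)c(C(=O)CCC)c(O)c(c1O)CC1=C(O)C(C)(C)C(O)=C(C(=O)CCC)C1=O
A4 | alternative 1 | phenylboronic acid | OB(O)c1ccccc1
A5 | alternative 2 | tetramer with new rings B and B' bearing hydroxyl, ethoxy and triisopropylsilyloxy groups, rings C and C' as trimethyl ethers | CCOc1cc(O)c(c(O[Si](C(C)C)(C(C)C)C(C)C)c1)Cc1c(OC)cc(OC)c(c1OC)Cc1c(OC)cc(OC)c(Cc2c(O)cc(OCC)cc2O[Si](C(C)C)(C(C)C)C(C)C)c1OC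
A6 | alternative 2 | bis{2,4,6-trimethoxy-3-[3-(triisopropylsilyloxy)prop-2-yn-1-yl]phenyl}methane | CC(C)[Si](C(C)C)(C(C)C)OC#CCc1c(OC)cc(OC)c(c1OC)Cc1c(OC)cc(OC)c(CC#CO[Si](C(C)C)(C(C)C)C(C)C)c1OC
A7 | alternative 2 | 3-ethoxycyclobut-2-en-1-one | CCOC1=CC(=O)C1
A8 | alternative 3 | 3,3'-methylenebis[4-hydroxy-6-(2-oxopentyl)-2H-pyran-2-one] | CCCC(=O)Cc1cc(O)c(Cc2c(O)cc(CC(=O)CCC)oc2=O)c(=O)o1
A9 | alternative 3 | magnesium dimethoxide | [Mg+2].[O-]C.[O-]C
A10 | alternative 3 | bis(3-butanoyl-2,4,6-trihydroxyphenyl)methane (same compound as 4) | CCCC(=O)c1c(O)cc(O)c(c1O)Cc1c(O)cc(O)c(C(=O)CCC)c1O
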